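**Retrosynthetic overview**

- The route rests on C2 of dihydrofuran ring D (O1–C2–C3–C3a=C7a, fused to styrylpyranone ring F, with pyranone ring P on C3). C2 is benzylic and para to an aryl oxygen, and it lies 1,5 to the C4 oxygen of ring F.
- The last step cleaves the four aryl methyl ethers. Before it, the O1–C2 bond is disconnected to an open-chain bis-pyranone with one stereocentre (C3), which closes by benzylic hydride abstraction and trapping by the ring F hydroxyl.
- Ring P of that precursor comes from a carboxyl group on C3 by dioxinone acylation and acylketene lactonisation. The carboxyl is a former nitromethyl group.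
- C3 is set by a squaramide-catalysed Michael addition of the 4-hydroxy-6-styrylpyranone (ring F) to (E)-3-aryl-1-nitroprop-1-ene. The styrylpyranone comes from 4-hydroxy-6-methyl-2H-pyran-2-one by dianion aldol addition to 3,4-dimethoxybenzaldehyde and dehydration.
- Order of ring formation: ring F is brought in with the starting pyranone, then ring P is built, then ring D.

Key step: step 10

Assumption: the quinidine-derived squaramide is taken to give the (S)-adduct in step 4; if the sense of induction is the opposite one, the quinine-derived pseudo-enantiomer of the catalyst is used instead.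

**Step 1**
Reactants: 1 4-hydroxy-6-methyl-2H-pyran-2-one; 2 3,4-dimethoxybenzaldehyde
Product: 4 6-[2-(3,4-dimethoxyphenyl)-2-hydroxyethyl]-4-hydroxy-2H-pyran-2-one (racemic), via dilithium dianion 3 (not isolated)
Conditions: 1, LiN(iPr)2 (2.2 equiv), THF, −78 → −40 °C; then 2, −78 °C; AcOH quench
Reagents that add atoms: none
Why: Two equivalents of the amide base should deprotonate first the 4-hydroxyl and then the 6-methyl group of the pyranone (lateral metalation of a vinylogous acid), and the dianion reacts at its more basic exocyclic carbon in an aldol addition to the non-enolisable aldehyde.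

**Step 2**
Reactants: 4 6-[2-(3,4-dimethoxyphenyl)-2-hydroxyethyl]-4-hydroxy-2H-pyran-2-one
Product: 5 6-[(E)-2-(3,4-dimethoxyphenyl)ethenyl]-4-hydroxy-2H-pyran-2-one
Conditions: TsOH·H2O (10 mol%), toluene, 90 °C, dilute
Reagents that add atoms: none
Why: Acid-catalysed E1 dehydration should be easy because the para methoxy group assists ionisation of the benzylic alcohol, and loss of the neighbouring proton gives the fully conjugated, thermodynamically favoured E-styrylpyranone, while dilution holds back intermolecular alkylation of C3 of the pyranone.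

**Step 3**
Reactants: 6 (3,4-dimethoxyphenyl)acetaldehyde; 7 nitromethane
Product: 10 1,2-dimethoxy-4-[(2E)-3-nitroprop-2-en-1-yl]benzene, via nitroaldol 8 (not isolated), via mesylate 9 (not isolated)
Conditions: MeNO2 (excess), KOtBu (5 mol%), THF, 0 °C; then MsCl, iPr2NEt, CH2Cl2, −40 → −10 °C
Reagents that add atoms: none
Why: A Henry addition followed by mesylation and E1cB elimination should give the E-nitroalkene, and the cold, brief contact with a hindered amine is chosen so that the double bond does not migrate into conjugation with the arene.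

**Step 4**
Reactants: 5 6-[(E)-2-(3,4-dimethoxyphenyl)ethenyl]-4-hydroxy-2H-pyran-2-one; 10 1,2-dimethoxy-4-[(2E)-3-nitroprop-2-en-1-yl]benzene
Product: 11 6-[(E)-2-(3,4-dimethoxyphenyl)ethenyl]-3-[(2S)-1-(3,4-dimethoxyphenyl)-3-nitropropan-2-yl]-4-hydroxy-2H-pyran-2-one
Conditions: 3-{[3,5-bis(trifluoromethyl)phenyl]amino}-4-{[(9R)-6'-methoxycinchonan-9-yl]amino}cyclobut-3-ene-1,2-dione (5 mol%), CH2Cl2/THF, −20 °C
Reagents that add atoms: none
Why: In this bifunctional squaramide-catalysed Michael addition the squaramide N–H bonds bind the nitro group and the quinuclidine holds the pyranone enol, so that C3 of the pyranone should attack one face of the nitroalkene and set the (S) centre, while the acidic pronucleophile buffers the amine against nitroalkene isomerisation.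

**Step 5**
Reactants: 11 6-[(E)-2-(3,4-dimethoxyphenyl)ethenyl]-3-[(2S)-1-(3,4-dimethoxyphenyl)-3-nitropropan-2-yl]-4-hydroxy-2H-pyran-2-one
Product: 12 6-[(E)-2-(3,4-dimethoxyphenyl)ethenyl]-3-[(2S)-1-(3,4-dimethoxyphenyl)-3-nitropropan-2-yl]-4-(methoxymethoxy)-2H-pyran-2-one
Conditions: MOMCl, iPr2NEt, CH2Cl2, 0 °C
Reagents that add atoms: chloromethyl methyl ether COCCl
Why: O-alkylation of the vinylogous acid should be clean because C3 is blocked and the far less acidic nitromethyl group stays protonated; the ether masks the enol for the base and acyl-transfer chemistry that follows.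

**Step 6**
Reactants: 12 6-[(E)-2-(3,4-dimethoxyphenyl)ethenyl]-3-[(2S)-1-(3,4-dimethoxyphenyl)-3-nitropropan-2-yl]-4-(methoxymethoxy)-2H-pyran-2-one
Product: 13 (2S)-3-(3,4-dimethoxyphenyl)-2-{6-[(E)-2-(3,4-dimethoxyphenyl)ethenyl]-4-(methoxymethoxy)-2-oxo-2H-pyran-3-yl}propanoic acid
Conditions: NaNO2, AcOH, DMSO, 35 °C
Reagents that add atoms: sodium nitrite [Na+].[O-]N=O; water O
Why: This Nef-type oxidation of a primary nitroalkane (nitrosation to the nitrolic acid, nitrile oxide, hydrolysis) runs in a weakly acidic medium in which the neighbouring stereocentre is not enolised, and dimethoxyarenes and the styryl group are inert to nitrous acid.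

**Step 7**
Reactants: 13 (2S)-3-(3,4-dimethoxyphenyl)-2-{6-[(E)-2-(3,4-dimethoxyphenyl)ethenyl]-4-(methoxymethoxy)-2-oxo-2H-pyran-3-yl}propanoic acid; 14 2,2,6-trimethyl-4H-1,3-dioxin-4-one
Product: 17 6-[(3S)-4-(3,4-dimethoxyphenyl)-3-{6-[(E)-2-(3,4-dimethoxyphenyl)ethenyl]-4-(methoxymethoxy)-2-oxo-2H-pyran-3-yl}-2-oxobutyl]-2,2-dimethyl-4H-1,3-dioxin-4-one, via lithium dienolate 15 (not isolated), via acylimidazole 16 (not isolated)
Conditions: 13, 1,1'-carbonyldiimidazole, THF, 0 °C → rt; added to 14 (2.2 equiv), LiN(SiMe3)2 (2.3 equiv), THF, −78 °C; AcOH quench at −78 °C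
Reagents that add atoms: none
Why: The lithium dienolate of the dioxinone should be acylated at its γ-carbon by the acylimidazole (vinylogous Claisen condensation); at −78 °C addition should outrun α-deprotonation, and the product rests as the enolate of the CH2 between its two carbonyls, so the adjacent centre is not enolised before the cold acidic quench.

**Step 8**
Reactants: 17 6-[(3S)-4-(3,4-dimethoxyphenyl)-3-{6-[(E)-2-(3,4-dimethoxyphenyl)ethenyl]-4-(methoxymethoxy)-2-oxo-2H-pyran-3-yl}-2-oxobutyl]-2,2-dimethyl-4H-1,3-dioxin-4-one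
Product: 19 3-[(1S)-2-(3,4-dimethoxyphenyl)-1-(4-hydroxy-2-oxo-2H-pyran-6-yl)ethyl]-6-[(E)-2-(3,4-dimethoxyphenyl)ethenyl]-4-(methoxymethoxy)-2H-pyran-2-one, via acylketene 18 (not isolated)
Conditions: toluene, 110 °C
Reagents that add atoms: none
Why: Neutral thermolysis should give the acylketene (retro-hetero-Diels–Alder), and the ketone enolises towards its doubly activated CH2, away from the stereocentre, so that lactonisation builds ring P without epimerisation.

**Step 9**
Reactants: 19 3-[(1S)-2-(3,4-dimethoxyphenyl)-1-(4-hydroxy-2-oxo-2H-pyran-6-yl)ethyl]-6-[(E)-2-(3,4-dimethoxyphenyl)ethenyl]-4-(methoxymethoxy)-2H-pyran-2-one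
Product: 20 3-[(1S)-2-(3,4-dimethoxyphenyl)-1-(4-hydroxy-2-oxo-2H-pyran-6-yl)ethyl]-6-[(E)-2-(3,4-dimethoxyphenyl)ethenyl]-4-hydroxy-2H-pyran-2-one
Conditions: TFA, EtSH, CH2Cl2, 0 °C
Reagents that add atoms: none
Why: Acidolysis of the acetal should be easy because the pyranone enolate is a good leaving group, and the thiol captures the methoxymethyl cation so that it cannot alkylate the nucleophilic C3 of ring P or the arenes.

**Step 10**
Reactants: 20 3-[(1S)-2-(3,4-dimethoxyphenyl)-1-(4-hydroxy-2-oxo-2H-pyran-6-yl)ethyl]-6-[(E)-2-(3,4-dimethoxyphenyl)ethenyl]-4-hydroxy-2H-pyran-2-one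
Product: 22 6-{(2R,3R)-2-(3,4-dimethoxyphenyl)-6-[(E)-2-(3,4-dimethoxyphenyl)ethenyl]-4-oxo-2,3-dihydro-4H-furo[3,2-c]pyran-3-yl}-4-hydroxy-2H-pyran-2-one, via benzylic cation 21 (not isolated)
Conditions: DDQ (1.05 equiv), 1,4-dioxane, 4 Å molecular sieves, 10 °C → rt, dilute, dark
Reagents that add atoms: none
Why: DDQ should form a charge-transfer complex with the 3,4-dimethoxyphenyl ring and take hydride from its benzylic CH2, the only sp3 C–H of 20 conjugated to a donor arene, to give cation 21, which is delocalised onto the para methoxy oxygen as a quinone-methide oxonium ion. The closest known reaction type is the DDQ-mediated dehydrogenative cyclisation of 2-(2-arylethyl)phenols and of 4-arylbutanoic acids, in which a para-alkoxybenzylic cation is trapped by an internal oxygen nucleophile. The 4-hydroxyl of ring F then adds to the cationic carbon in a 5-exo-trig closure (the π bond that is consumed, C2 to the aryl ipso carbon, lies outside the new ring), which forms O1–C2 and ring D. The new centre C2 is controlled by C3: the oxygen adds to the face of the planar cation that places the aryl group anti to ring P, and since the benzylic C2–O1 bond can re-ionise, equilibration also ends at the trans (2R,3R) isomer. The step needs selectivity for this CH2 and for trapping by ring F, which the substrate secures because the ring F oxygen sits 1,5 to the cation, the ring P hydroxyl could reach it only through an impossible meta-bridged ring, and the C3 hydrogen, flanked by two electron-poor pyranones, is no hydride donor. One equivalent of oxidant, low temperature and dilution are used so that a second hydride abstraction at C2 (aromatisation of ring D to the furan) and intermolecular alkylation of C3 of ring P do not compete.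

**Step 11**
Reactants: 22 6-{(2R,3R)-2-(3,4-dimethoxyphenyl)-6-[(E)-2-(3,4-dimethoxyphenyl)ethenyl]-4-oxo-2,3-dihydro-4H-furo[3,2-c]pyran-3-yl}-4-hydroxy-2H-pyran-2-one
Product: 23 6-{(2R,3R)-2-(3,4-dihydroxyphenyl)-6-[(E)-2-(3,4-dihydroxyphenyl)ethenyl]-4-oxo-2,3-dihydro-4H-furo[3,2-c]pyran-3-yl}-4-hydroxy-2H-pyran-2-one (CNP0229149.3)
Conditions: BBr3 (10 equiv), CH2Cl2, −78 → 0 °C; MeOH, then H2O
Reagents that add atoms: none
Why: Lewis-acid cleavage of the aryl methyl ethers (boron coordination, then SN2 loss of bromomethane) should leave the pyranone lactones and the alkene intact at low temperature, and any reversible ionisation of C2–O1 returns to the favoured trans isomer.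

**Compound list**

1 | 4-hydroxy-6-methyl-2H-pyran-2-one | Cc1cc(O)cc(=O)o1 | starting material
2 | 3,4-dimethoxybenzaldehyde | COc1ccc(C=O)cc1OC | starting material
3 | dilithium 6-methylidene-6H-pyran-2,4-diolate (dianion of 1) | [Li+].[Li+].C=C1C=C([O-])C=C([O-])O1 | intermediate
4 | 6-[2-(3,4-dimethoxyphenyl)-2-hydroxyethyl]-4-hydroxy-2H-pyran-2-one (racemic) | COc1ccc(C(O)Cc2cc(O)cc(=O)o2)cc1OC | intermediate
5 | 6-[(E)-2-(3,4-dimethoxyphenyl)ethenyl]-4-hydroxy-2H-pyran-2-one | COc1ccc(/C=C/c2cc(O)cc(=O)o2)cc1OC | intermediate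
6 | (3,4-dimethoxyphenyl)acetaldehyde | COc1ccc(CC=O)cc1OC | starting material
7 | nitromethane | C[N+](=O)[O-] | starting material
8 | 1-(3,4-dimethoxyphenyl)-3-nitropropan-2-ol (racemic) | COc1ccc(CC(O)C[N+](=O)[O-])cc1OC | intermediate
9 | 1-(3,4-dimethoxyphenyl)-3-nitropropan-2-yl methanesulfonate (racemic) | COc1ccc(CC(C[N+](=O)[O-])OS(C)(=O)=O)cc1OC | intermediate
10 | 1,2-dimethoxy-4-[(2E)-3-nitroprop-2-en-1-yl]benzene | COc1ccc(C/C=C/[N+](=O)[O-])cc1OC | intermediate
11 | 6-[(E)-2-(3,4-dimethoxyphenyl)ethenyl]-3-[(2S)-1-(3,4-dimethoxyphenyl)-3-nitropropan-2-yl]-4-hydroxy-2H-pyran-2-one | [O-][N+](=O)C[C@@H](Cc1ccc(OC)c(OC)c1)c1c(O)cc(/C=C/c2ccc(OC)c(OC)c2)oc1=O | intermediate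
12 | 6-[(E)-2-(3,4-dimethoxyphenyl)ethenyl]-3-[(2S)-1-(3,4-dimethoxyphenyl)-3-nitropropan-2-yl]-4-(methoxymethoxy)-2H-pyran-2-one | [O-][N+](=O)C[C@@H](Cc1ccc(OC)c(OC)c1)c1c(OCOC)cc(/C=C/c2ccc(OC)c(OC)c2)oc1=O | intermediate
13 | (2S)-3-(3,4-dimethoxyphenyl)-2-{6-[(E)-2-(3,4-dimethoxyphenyl)ethenyl]-4-(methoxymethoxy)-2-oxo-2H-pyran-3-yl}propanoic acid | OC(=O)[C@@H](Cc1ccc(OC)c(OC)c1)c1c(OCOC)cc(/C=C/c2ccc(OC)c(OC)c2)oc1=O | intermediate
14 | 2,2,6-trimethyl-4H-1,3-dioxin-4-one | CC1=CC(=O)OC(C)(C)O1 | starting material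
15 | lithium 2,2-dimethyl-6-methylidene-6H-1,3-dioxin-4-olate (lithium dienolate of 14) | [Li+].[O-]C1=CC(=C)OC(C)(C)O1 | intermediate
16 | N-acylimidazole of 13 | O=C(n1ccnc1)[C@@H](Cc1ccc(OC)c(OC)c1)c1c(OCOC)cc(/C=C/c2ccc(OC)c(OC)c2)oc1=O | intermediate
17 | 6-[(3S)-4-(3,4-dimethoxyphenyl)-3-{6-[(E)-2-(3,4-dimethoxyphenyl)ethenyl]-4-(methoxymethoxy)-2-oxo-2H-pyran-3-yl}-2-oxobutyl]-2,2-dimethyl-4H-1,3-dioxin-4-one | CC1(C)OC(CC(=O)[C@@H](Cc2ccc(OC)c(OC)c2)c2c(OCOC)cc(/C=C/c3ccc(OC)c(OC)c3)oc2=O)=CC(=O)O1 | intermediate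
18 | (6S)-7-(3,4-dimethoxyphenyl)-6-{6-[(E)-2-(3,4-dimethoxyphenyl)ethenyl]-4-(methoxymethoxy)-2-oxo-2H-pyran-3-yl}hept-1-ene-1,3,5-trione (acylketene) | O=C=CC(=O)CC(=O)[C@@H](Cc1ccc(OC)c(OC)c1)c1c(OCOC)cc(/C=C/c2ccc(OC)c(OC)c2)oc1=O | intermediate
19 | 3-[(1S)-2-(3,4-dimethoxyphenyl)-1-(4-hydroxy-2-oxo-2H-pyran-6-yl)ethyl]-6-[(E)-2-(3,4-dimethoxyphenyl)ethenyl]-4-(methoxymethoxy)-2H-pyran-2-one | O=c1cc(O)cc([C@@H](Cc2ccc(OC)c(OC)c2)c2c(OCOC)cc(/C=C/c3ccc(OC)c(OC)c3)oc2=O)o1 | intermediate
20 | 3-[(1S)-2-(3,4-dimethoxyphenyl)-1-(4-hydroxy-2-oxo-2H-pyran-6-yl)ethyl]-6-[(E)-2-(3,4-dimethoxyphenyl)ethenyl]-4-hydroxy-2H-pyran-2-one (key-step precursor) | O=c1cc(O)cc([C@@H](Cc2ccc(OC)c(OC)c2)c2c(O)cc(/C=C/c3ccc(OC)c(OC)c3)oc2=O)o1 | intermediate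
21 | benzylic (para-quinone-methide oxonium) cation from 20, paired with the hydroquinone anion of DDQ | O=c1cc(O)cc([C@@H]([CH+]c2ccc(OC)c(OC)c2)c2c(O)cc(/C=C/c3ccc(OC)c(OC)c3)oc2=O)o1 | intermediate
22 | 6-{(2R,3R)-2-(3,4-dimethoxyphenyl)-6-[(E)-2-(3,4-dimethoxyphenyl)ethenyl]-4-oxo-2,3-dihydro-4H-furo[3,2-c]pyran-3-yl}-4-hydroxy-2H-pyran-2-one (key-step product) | O=c1cc(O)cc([C@@H]2c3c(cc(/C=C/c4ccc(OC)c(OC)c4)oc3=O)O[C@H]2c2ccc(OC)c(OC)c2)o1 | intermediate
23 | 6-{(2R,3R)-2-(3,4-dihydroxyphenyl)-6-[(E)-2-(3,4-dihydroxyphenyl)ethenyl]-4-oxo-2,3-dihydro-4H-furo[3,2-c]pyran-3-yl}-4-hydroxy-2H-pyran-2-one | O=c1cc(O)cc([C@@H]2c3c(cc(/C=C/c4ccc(O)c(O)c4)oc3=O)O[C@H]2c2ccc(O)c(O)c2)o1 | target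

**Step count**

Total: 11 steps. Longest linear sequence: 10 steps (steps 1, 2 and 4 to 11, from compound 1); step 3 is a one-step branch.

**Steps most likely to fail**

Step 10 (key step). Hydride transfer may be slow because two electron-poor pyranones sit next to the reacting carbon. The cation may lose the C3 proton to give an alkene instead of being trapped. A second hydride abstraction may aromatise ring D, or C3 of ring P of a second molecule may alkylate the cation. The fallback reverses the order of deprotection and ring closure; it sets out from 20 and comes back at 23, so it also replaces step 11. 20 would be treated with BBr3 in CH2Cl2 (−78 → 0 °C), at a stage where no benzylic C–O bond is exposed to the Lewis acid, to give 3-[(1S)-2-(3,4-dihydroxyphenyl)-1-(4-hydroxy-2-oxo-2H-pyran-6-yl)ethyl]-6-[(E)-2-(3,4-dihydroxyphenyl)ethenyl]-4-hydroxy-2H-pyran-2-one F1. Two-electron oxidation of the alkyl-substituted catechol of F1 with Ag2O (1 equiv, acetone/MeCN, 0 °C) is a much easier oxidation than hydride abstraction from a dimethoxyarene, and the styryl catechol, conjugated to the electron-poor pyranone, should be oxidised less readily. It should give the para-quinone methide 3-[(1S)-2-(3-hydroxy-4-oxocyclohexa-2,5-dien-1-ylidene)-1-(4-hydroxy-2-oxo-2H-pyran-6-yl)ethyl]-6-[(E)-2-(3,4-dihydroxyphenyl)ethenyl]-4-hydroxy-2H-pyran-2-one F2. The ring F hydroxyl should trap F2 in the same 5-exo closure to give 23, and a wash with aqueous Na2S2O4 returns any catechol that was oxidised further.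

Step 7. The basic dienolate may deprotonate the hindered acylimidazole at its α-carbon (ketene formation) faster than it adds, which would erode the C3 centre, or acylation may simply stall. The fallback replaces enolate acylation by a base-free acylation of a bis-silyl dienol ether; it sets out from 13 and comes back at 19. 13 would be converted with 1-chloro-N,N,2-trimethylprop-1-en-1-amine (CH2Cl2, 0 °C, neutral) into (2S)-3-(3,4-dimethoxyphenyl)-2-{6-[(E)-2-(3,4-dimethoxyphenyl)ethenyl]-4-(methoxymethoxy)-2-oxo-2H-pyran-3-yl}propanoyl chloride F3. F3 would be added to 1-methoxy-1,3-bis(trimethylsilyloxy)buta-1,3-diene (CH2Cl2, −78 °C → rt), which is acylated at its terminal carbon and gives, after aqueous work-up, methyl (6S)-7-(3,4-dimethoxyphenyl)-6-{6-[(E)-2-(3,4-dimethoxyphenyl)ethenyl]-4-(methoxymethoxy)-2-oxo-2H-pyran-3-yl}-3,5-dioxoheptanoate F4. One equivalent of DBU in toluene at rt should then lactonise F4 to 19, because the base rests on the doubly activated methylene groups and not on the stereocentre.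

Step 4. The amine catalyst may move the nitroalkene double bond into conjugation with the arene before addition occurs, and facial discrimination may be poor because the substituent on the nitroalkene is a flexible CH2Ar group. The fallback replaces asymmetric catalysis by classical resolution; it sets out from 5 and 10 and comes back at 11. 5 and 10 would be combined without any amine (NaOAc 10 mol%, EtOH/H2O, 40 °C), where the only base is the weakly basic pyranone enolate, to give racemic 6-[(E)-2-(3,4-dimethoxyphenyl)ethenyl]-3-[1-(3,4-dimethoxyphenyl)-3-nitropropan-2-yl]-4-hydroxy-2H-pyran-2-one F5. The acidic enol of F5 allows salt resolution: crystallisation with the required enantiomer of 1-phenylethylamine from EtOH/EtOAc should give the less soluble 1-phenylethylammonium salt of the (S)-enolate F6, and acidification of F6 with dilute HCl returns 11.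

**Further compounds**

F1 | step 10 | 3-[(1S)-2-(3,4-dihydroxyphenyl)-1-(4-hydroxy-2-oxo-2H-pyran-6-yl)ethyl]-6-[(E)-2-(3,4-dihydroxyphenyl)ethenyl]-4-hydroxy-2H-pyran-2-one | O=c1cc(O)cc([C@@H](Cc2ccc(O)c(O)c2)c2c(O)cc(/C=C/c3ccc(O)c(O)c3)oc2=O)o1
F2 | step 10 | 3-[(1S)-2-(3-hydroxy-4-oxocyclohexa-2,5-dien-1-ylidene)-1-(4-hydroxy-2-oxo-2H-pyran-6-yl)ethyl]-6-[(E)-2-(3,4-dihydroxyphenyl)ethenyl]-4-hydroxy-2H-pyran-2-one | O=c1cc(O)cc([C@@H](C=C2C=CC(=O)C(O)=C2)c2c(O)cc(/C=C/c3ccc(O)c(O)c3)oc2=O)o1
F3 | step 7 | (2S)-3-(3,4-dimethoxyphenyl)-2-{6-[(E)-2-(3,4-dimethoxyphenyl)ethenyl]-4-(methoxymethoxy)-2-oxo-2H-pyran-3-yl}propanoyl chloride | O=C(Cl)[C@@H](Cc1ccc(OC)c(OC)c1)c1c(OCOC)cc(/C=C/c2ccc(OC)c(OC)c2)oc1=O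
F4 | step 7 | methyl (6S)-7-(3,4-dimethoxyphenyl)-6-{6-[(E)-2-(3,4-dimethoxyphenyl)ethenyl]-4-(methoxymethoxy)-2-oxo-2H-pyran-3-yl}-3,5-dioxoheptanoate | COC(=O)CC(=O)CC(=O)[C@@H](Cc1ccc(OC)c(OC)c1)c1c(OCOC)cc(/C=C/c2ccc(OC)c(OC)c2)oc1=O
F5 | step 4 | racemic 6-[(E)-2-(3,4-dimethoxyphenyl)ethenyl]-3-[1-(3,4-dimethoxyphenyl)-3-nitropropan-2-yl]-4-hydroxy-2H-pyran-2-one | [O-][N+](=O)CC(Cc1ccc(OC)c(OC)c1)c1c(O)cc(/C=C/c2ccc(OC)c(OC)c2)oc1=O
F6 | step 4 | 1-phenylethylammonium salt of the (S)-enolate of 11 (cation drawn without its configuration) | [O-][N+](=O)C[C@@H](Cc1ccc(OC)c(OC)c1)c1c([O-])cc(/C=C/c2ccc(OC)c(OC)c2)oc1=O.CC([NH3+])c1ccccc1
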